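**Retrosynthetic overview**
1. Last step: one hydrogenation converts an (E)-stilbene carrying five benzyl ethers into the target (C=C saturation plus global O-debenzylation).
2. Stilbene <= 1,2-diarylethanol <= deoxybenzoin <= beta-keto ester (dehydration, hydride reduction, Krapcho dealkoxycarbonylation).
3. Key disconnection: the bridge C-C bond, made by a crossed Claisen condensation between the ring A arylacetate enolate and the ring B methyl benzoate.
4. All three 4-hydroxybenzyl arms come from one benzylic zinc reagent. It is Negishi-coupled twice to the ring A 2,6-dibromide and once to the ring B 4-bromide, before the fragments are joined.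
5. No ring is formed, since all five benzene rings are bought. The ring A OH/OMe difference is set in the first step by thiolate mono-demethylation.

Assumption 1: the target SMILES has no stereocentre and no stereogenic double bond, so the compound is achiral and there is no enantiomer to select; the transient stereocentres in 18 and 20 are racemic and are erased later.
Assumption 2: in step 13 the species that have lost only some of the five benzyl groups are too many to number, so only the first-formed saturated compound 22 is listed.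

**Route**

Step 1
Reactants: 1 2-(3,5-dimethoxyphenyl)acetic acid
Product: 2 2-(3-hydroxy-5-methoxyphenyl)acetic acid
Conditions: NaSEt (3.5 equiv), DMF, 140 °C, 3 h; then 2 M HCl
Reagents that add atoms: none
Why: This is an SN2 cleavage of an aryl methyl ether by thiolate, and it stops after one methyl because the phenoxide formed (next to the carboxylate) makes a second attack far slower, so the symmetric diether is desymmetrised without a statistical mixture.

Step 2
Reactants: 2 2-(3-hydroxy-5-methoxyphenyl)acetic acid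
Product: 3 methyl 2-(3-hydroxy-5-methoxyphenyl)acetate
Conditions: MeOH, H2SO4 (cat.), reflux, 6 h
Reagents that add atoms: methanol, CO
Why: Fischer esterification converts only the carboxylic acid and leaves the phenol and the aryl methyl ether untouched.

Step 3
Reactants: 3 methyl 2-(3-hydroxy-5-methoxyphenyl)acetate
Product: 4 methyl 2-[3-(benzyloxy)-5-methoxyphenyl]acetate
Conditions: BnBr (1.1 equiv), K2CO3 (2 equiv), acetone, reflux, 6 h
Reagents that add atoms: benzyl bromide, BrCc1ccccc1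
Why: In this Williamson ether synthesis K2CO3 deprotonates only the phenol and not the ester alpha-CH2, and the benzyl ether is orthogonal to the methyl ether that must remain.

Step 4
Reactants: 4 methyl 2-[3-(benzyloxy)-5-methoxyphenyl]acetate
Product: 7 methyl 2-[3-(benzyloxy)-2,6-dibromo-5-methoxyphenyl]acetate, via monobromide next to OMe 5 (not isolated), via monobromide next to OBn 6 (not isolated)
Conditions: NBS (2.05 equiv), MeCN, 0 °C to rt, dark, 4 h
Reagents that add atoms: N-bromosuccinimide, O=C1CCC(=O)N1Br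
Why: Electrophilic aromatic bromination takes the two positions that are para to one alkoxy group and ortho to the other, while the crowded site between the two alkoxy groups stays C-H with two equivalents, and the polar dark conditions suppress radical benzylic bromination.

Step 5
Reactants: 8 4-(benzyloxy)benzyl chloride
Product: 9 [4-(benzyloxy)benzyl]zinc chloride (LiCl-solubilised THF stock solution, titrated and used in steps 6 and 8)
Conditions: Zn dust (2 equiv), LiCl (2 equiv), THF, 25 °C, 5 h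
Reagents that add atoms: zinc, [Zn]
Why: LiCl-promoted direct zinc insertion into the benzylic C-Cl bond gives a soluble benzylic zinc chloride with little Wurtz coupling and tolerates the ether.

Step 6
Reactants: 7 methyl 2-[3-(benzyloxy)-2,6-dibromo-5-methoxyphenyl]acetate; 9 [4-(benzyloxy)benzyl]zinc chloride (2.8 equiv)
Product: 12 methyl 2-{3-(benzyloxy)-2,6-bis[4-(benzyloxy)benzyl]-5-methoxyphenyl}acetate, via 6-benzylated 2-bromide 10 (not isolated), via 2-benzylated 6-bromide 11 (not isolated)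
Conditions: Pd(OAc)2 (4 mol%), SPhos (8 mol%), THF, 60 °C, 16 h
Reagents that add atoms: none
Why: In this double Negishi cross-coupling the bulky electron-rich biarylphosphine lets zerovalent palladium insert into the ortho-flanked electron-rich C-Br bonds, and the weakly basic benzylic zinc reagent leaves the ester and its alpha-protons alone.

Step 7
Reactants: 13 methyl 4-bromo-3-hydroxybenzoate
Product: 14 methyl 3-(benzyloxy)-4-bromobenzoate
Conditions: BnBr (1.1 equiv), K2CO3 (2 equiv), DMF, rt, 12 h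
Reagents that add atoms: benzyl bromide, BrCc1ccccc1
Why: This Williamson ether synthesis on an acidic phenol is clean, and the ester and aryl bromide are inert to carbonate.

Step 8
Reactants: 14 methyl 3-(benzyloxy)-4-bromobenzoate; 9 [4-(benzyloxy)benzyl]zinc chloride (1.3 equiv)
Product: 15 methyl 3-(benzyloxy)-4-[4-(benzyloxy)benzyl]benzoate
Conditions: Pd(OAc)2 (1 mol%), SPhos (2 mol%), THF, 25 °C, 4 h
Reagents that add atoms: none
Why: This Negishi cross-coupling uses an aryl bromide activated by the para ester and hindered on one side only, which is a very favourable case, and the ester is tolerated.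

Step 9 (key C-C bond)
Reactants: 12 methyl 2-{3-(benzyloxy)-2,6-bis[4-(benzyloxy)benzyl]-5-methoxyphenyl}acetate; 15 methyl 3-(benzyloxy)-4-[4-(benzyloxy)benzyl]benzoate
Product: 18 methyl 2-{3-(benzyloxy)-2,6-bis[4-(benzyloxy)benzyl]-5-methoxyphenyl}-3-{3-(benzyloxy)-4-[4-(benzyloxy)benzyl]phenyl}-3-oxopropanoate (racemic), via ester lithium enolate 16 (not isolated), via keto ester lithium salt 17 (not isolated)
Conditions: 12, LiN(SiMe3)2 (1.1 equiv), THF, -78 °C, 45 min; add 15 (1.1 equiv); LiN(SiMe3)2 (1.2 equiv) dropwise, -78 °C to rt, 12 h; then AcOH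
Reagents that add atoms: none
Why: In this crossed Claisen condensation only 12 forms an ester enolate, 12 is too hindered to self-condense and 15 has no alpha-hydrogen, irreversible deprotonation to 17 drives the reaction, and the new alpha-stereocentre is racemic and is removed in step 10.

Step 10
Reactants: 18 beta-keto ester from step 9
Product: 19 2-{3-(benzyloxy)-2,6-bis[4-(benzyloxy)benzyl]-5-methoxyphenyl}-1-{3-(benzyloxy)-4-[4-(benzyloxy)benzyl]phenyl}ethan-1-one
Conditions: LiCl (3 equiv), H2O (5 equiv), DMSO, 150 °C, 3 h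
Reagents that add atoms: none
Why: In the Krapcho dealkoxycarbonylation chloride attacks the unhindered O-methyl carbon, the beta-keto carboxylate loses CO2, and the near-neutral medium avoids retro-Claisen cleavage and leaves all the ethers intact.

Step 11
Reactants: 19 deoxybenzoin from step 10
Product: 20 2-{3-(benzyloxy)-2,6-bis[4-(benzyloxy)benzyl]-5-methoxyphenyl}-1-{3-(benzyloxy)-4-[4-(benzyloxy)benzyl]phenyl}ethan-1-ol (racemic)
Conditions: NaBH4 (1.5 equiv), THF/MeOH 4:1, 0 °C to rt, 2 h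
Reagents that add atoms: none
Why: Borohydride reduction works well because the carbonyl sits next to the unhindered ring B, and the racemic carbinol centre is erased in step 12.

Step 12
Reactants: 20 1,2-diarylethanol from step 11
Product: 21 (E)-1-(benzyloxy)-2,4-bis[4-(benzyloxy)benzyl]-3-(2-{3-(benzyloxy)-4-[4-(benzyloxy)benzyl]phenyl}ethenyl)-5-methoxybenzene
Conditions: p-TsOH·H2O (10 mol%), toluene (0.02 M), reflux, Dean-Stark, 1-2 h
Reagents that add atoms: none
Why: Acid-catalysed E1 dehydration of the secondary benzylic alcohol gives the conjugated and thermodynamically preferred E-stilbene, high dilution disfavours intermolecular Friedel-Crafts trapping, and the alkene geometry is irrelevant after step 13.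

Step 13
Reactants: 21 (E)-stilbene from step 12
Product: 23 2,4-bis(4-hydroxybenzyl)-3-{2-[3-hydroxy-4-(4-hydroxybenzyl)phenyl]ethyl}-5-methoxyphenol (CNP0207338.0), via penta-O-benzyl bibenzyl 22 (not isolated)
Conditions: H2 (3 bar), Pd/C (10 wt% Pd), THF/MeOH 1:1, rt, 16 h
Reagents that add atoms: none
Why: Heterogeneous catalytic hydrogenation saturates the alkene and hydrogenolyses the five aryl benzyl ethers, the aryl methyl ether and the diarylmethane C-C bonds are inert, and no stereocentre is created.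

**Compound list**
1 | 2-(3,5-dimethoxyphenyl)acetic acid | COc1cc(CC(=O)O)cc(OC)c1 | starting material
2 | 2-(3-hydroxy-5-methoxyphenyl)acetic acid | COc1cc(O)cc(CC(=O)O)c1 | intermediate
3 | methyl 2-(3-hydroxy-5-methoxyphenyl)acetate | COC(=O)Cc1cc(O)cc(OC)c1 | intermediate
4 | methyl 2-[3-(benzyloxy)-5-methoxyphenyl]acetate | COC(=O)Cc1cc(OCc2ccccc2)cc(OC)c1 | intermediate
5 | methyl 2-[5-(benzyloxy)-2-bromo-3-methoxyphenyl]acetate | COC(=O)Cc1cc(OCc2ccccc2)cc(OC)c1Br | intermediate
6 | methyl 2-[3-(benzyloxy)-2-bromo-5-methoxyphenyl]acetate | COC(=O)Cc1cc(OC)cc(OCc2ccccc2)c1Br | intermediate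
7 | methyl 2-[3-(benzyloxy)-2,6-dibromo-5-methoxyphenyl]acetate | COC(=O)Cc1c(Br)c(OCc2ccccc2)cc(OC)c1Br | intermediate
8 | 4-(benzyloxy)benzyl chloride | ClCc1ccc(OCc2ccccc2)cc1 | starting material
9 | [4-(benzyloxy)benzyl]zinc chloride | Cl[Zn]Cc1ccc(OCc2ccccc2)cc1 | intermediate
10 | methyl 2-{3-(benzyloxy)-6-[4-(benzyloxy)benzyl]-2-bromo-5-methoxyphenyl}acetate | COC(=O)Cc1c(Br)c(OCc2ccccc2)cc(OC)c1Cc1ccc(OCc2ccccc2)cc1 | intermediate
11 | methyl 2-{3-(benzyloxy)-2-[4-(benzyloxy)benzyl]-6-bromo-5-methoxyphenyl}acetate | COC(=O)Cc1c(Br)c(OC)cc(OCc2ccccc2)c1Cc1ccc(OCc2ccccc2)cc1 | intermediate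
12 | methyl 2-{3-(benzyloxy)-2,6-bis[4-(benzyloxy)benzyl]-5-methoxyphenyl}acetate | COC(=O)Cc1c(Cc2ccc(OCc3ccccc3)cc2)c(OCc2ccccc2)cc(OC)c1Cc1ccc(OCc2ccccc2)cc1 | intermediate
13 | methyl 4-bromo-3-hydroxybenzoate | COC(=O)c1ccc(Br)c(O)c1 | starting material
14 | methyl 3-(benzyloxy)-4-bromobenzoate | COC(=O)c1ccc(Br)c(OCc2ccccc2)c1 | intermediate
15 | methyl 3-(benzyloxy)-4-[4-(benzyloxy)benzyl]benzoate | COC(=O)c1ccc(Cc2ccc(OCc3ccccc3)cc2)c(OCc2ccccc2)c1 | intermediate
16 | lithium enolate of ester 12 | [Li+].COC([O-])=Cc1c(Cc2ccc(OCc3ccccc3)cc2)c(OCc2ccccc2)cc(OC)c1Cc1ccc(OCc2ccccc2)cc1 | intermediate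
17 | lithium enolate salt of beta-keto ester 18 | [Li+].COC(=O)C(c1c(Cc2ccc(OCc3ccccc3)cc2)c(OCc2ccccc2)cc(OC)c1Cc1ccc(OCc2ccccc2)cc1)=C([O-])c1ccc(Cc2ccc(OCc3ccccc3)cc2)c(OCc2ccccc2)c1 | intermediate
18 | methyl 2-{3-(benzyloxy)-2,6-bis[4-(benzyloxy)benzyl]-5-methoxyphenyl}-3-{3-(benzyloxy)-4-[4-(benzyloxy)benzyl]phenyl}-3-oxopropanoate (racemic) | COC(=O)C(C(=O)c1ccc(Cc2ccc(OCc3ccccc3)cc2)c(OCc2ccccc2)c1)c1c(Cc2ccc(OCc3ccccc3)cc2)c(OCc2ccccc2)cc(OC)c1Cc1ccc(OCc2ccccc2)cc1 | intermediate
19 | 2-{3-(benzyloxy)-2,6-bis[4-(benzyloxy)benzyl]-5-methoxyphenyl}-1-{3-(benzyloxy)-4-[4-(benzyloxy)benzyl]phenyl}ethan-1-one | O=C(Cc1c(Cc2ccc(OCc3ccccc3)cc2)c(OCc2ccccc2)cc(OC)c1Cc1ccc(OCc2ccccc2)cc1)c1ccc(Cc2ccc(OCc3ccccc3)cc2)c(OCc2ccccc2)c1 | intermediate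
20 | 2-{3-(benzyloxy)-2,6-bis[4-(benzyloxy)benzyl]-5-methoxyphenyl}-1-{3-(benzyloxy)-4-[4-(benzyloxy)benzyl]phenyl}ethan-1-ol (racemic) | OC(Cc1c(Cc2ccc(OCc3ccccc3)cc2)c(OCc2ccccc2)cc(OC)c1Cc1ccc(OCc2ccccc2)cc1)c1ccc(Cc2ccc(OCc3ccccc3)cc2)c(OCc2ccccc2)c1 | intermediate
21 | (E)-1-(benzyloxy)-2,4-bis[4-(benzyloxy)benzyl]-3-(2-{3-(benzyloxy)-4-[4-(benzyloxy)benzyl]phenyl}ethenyl)-5-methoxybenzene | COc1cc(OCc2ccccc2)c(Cc2ccc(OCc3ccccc3)cc2)c(/C=C/c2ccc(Cc3ccc(OCc4ccccc4)cc3)c(OCc3ccccc3)c2)c1Cc1ccc(OCc2ccccc2)cc1 | intermediate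
22 | 1-(benzyloxy)-2,4-bis[4-(benzyloxy)benzyl]-3-(2-{3-(benzyloxy)-4-[4-(benzyloxy)benzyl]phenyl}ethyl)-5-methoxybenzene | COc1cc(OCc2ccccc2)c(Cc2ccc(OCc3ccccc3)cc2)c(CCc2ccc(Cc3ccc(OCc4ccccc4)cc3)c(OCc3ccccc3)c2)c1Cc1ccc(OCc2ccccc2)cc1 | intermediate
23 | 2,4-bis(4-hydroxybenzyl)-3-{2-[3-hydroxy-4-(4-hydroxybenzyl)phenyl]ethyl}-5-methoxyphenol (achiral) | COc1cc(O)c(Cc2ccc(O)cc2)c(CCc2ccc(Cc3ccc(O)cc3)c(O)c2)c1Cc1ccc(O)cc1 | target

**Step count**
Total step count: 13.
Longest linear sequence: 10 steps (steps 1, 2, 3, 4, 6, 9, 10, 11, 12, 13, from 1 to 23).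

**Three steps most likely to fail**

Step 6. Both C-Br bonds are electron-rich and flanked on both sides, so the double coupling may stall at 10 and 11 or give protodebromination.

- The fallback abandons cross-coupling and builds both arms by Friedel-Crafts acylation followed by ionic hydrogenation. It sets out from 4 and comes back at 12.
- 4-(Benzyloxy)benzoic acid and (CF3CO)2O (cat. H3PO4, CH2Cl2, 0 °C to rt) form 4-(benzyloxy)benzoic trifluoroacetic anhydride F1.
- This anhydride acylates 4 at the less crowded position para to OBn, giving methyl 2-{5-(benzyloxy)-2-[4-(benzyloxy)benzoyl]-3-methoxyphenyl}acetate F2.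
- Et3SiH and CF3CO2H in CH2Cl2 at 0 °C reduce this electron-rich diaryl ketone to methyl 2-{5-(benzyloxy)-2-[4-(benzyloxy)benzyl]-3-methoxyphenyl}acetate F3.
- A second acylation under the same conditions, at the remaining position para to OMe, gives methyl 2-{3-(benzyloxy)-2-[4-(benzyloxy)benzoyl]-6-[4-(benzyloxy)benzyl]-5-methoxyphenyl}acetate F4.
- The same silane reduction then delivers 12.
- The order in which the two open positions react does not matter, because both end up carrying the same group.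

Step 9. Enolate 16 is shielded by two ortho benzyl groups, and the diarylmethane CH2 of 15, para to the ester, is somewhat acidic towards excess amide base, so acylation by a methyl ester may be slow or messy.

- The fallback replaces the ester electrophile by an aldehyde (aldol addition, then oxidation). It sets out from 15 and 12 and comes back at 18.
- LiAlH4 (THF, 0 °C) reduces 15 to {3-(benzyloxy)-4-[4-(benzyloxy)benzyl]phenyl}methanol F5.
- MnO2 in CH2Cl2 then gives 3-(benzyloxy)-4-[4-(benzyloxy)benzyl]benzaldehyde F6.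
- Enolate 16, made from 12 with only 1.05 equiv LiN(SiMe3)2 at -78 °C, adds to the aldehyde within minutes at -78 °C. The product is methyl 2-{3-(benzyloxy)-2,6-bis[4-(benzyloxy)benzyl]-5-methoxyphenyl}-3-{3-(benzyloxy)-4-[4-(benzyloxy)benzyl]phenyl}-3-hydroxypropanoate F7, a racemic mixture of diastereomers.
- Dess-Martin periodinane in CH2Cl2 oxidises this mixture to 18.

Step 12. The benzylic cation is generated in a molecule with five benzyl ethers and a very nucleophilic ring A C-H, so Friedel-Crafts oligomers or benzyl migration could compete with elimination.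

- The fallback avoids cation chemistry and skips the stilbene. It sets out from 20 and comes back at 23.
- Ac2O, pyridine and DMAP (cat.) in CH2Cl2 give 2-{3-(benzyloxy)-2,6-bis[4-(benzyloxy)benzyl]-5-methoxyphenyl}-1-{3-(benzyloxy)-4-[4-(benzyloxy)benzyl]phenyl}ethyl acetate F8 (racemic).
- Hydrogenation over Pd/C (H2 3 bar, EtOAc/AcOH, rt to 40 °C) cleaves the benzylic C-OAc bond together with the five benzyl ethers and gives 23 directly.

Further compounds
F1 | step 6 | 4-(benzyloxy)benzoic trifluoroacetic anhydride | O=C(OC(=O)C(F)(F)F)c1ccc(OCc2ccccc2)cc1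
F2 | step 6 | methyl 2-{5-(benzyloxy)-2-[4-(benzyloxy)benzoyl]-3-methoxyphenyl}acetate | COC(=O)Cc1cc(OCc2ccccc2)cc(OC)c1C(=O)c1ccc(OCc2ccccc2)cc1
F3 | step 6 | methyl 2-{5-(benzyloxy)-2-[4-(benzyloxy)benzyl]-3-methoxyphenyl}acetate | COC(=O)Cc1cc(OCc2ccccc2)cc(OC)c1Cc1ccc(OCc2ccccc2)cc1
F4 | step 6 | methyl 2-{3-(benzyloxy)-2-[4-(benzyloxy)benzoyl]-6-[4-(benzyloxy)benzyl]-5-methoxyphenyl}acetate | COC(=O)Cc1c(C(=O)c2ccc(OCc3ccccc3)cc2)c(OCc2ccccc2)cc(OC)c1Cc1ccc(OCc2ccccc2)cc1
F5 | step 9 | {3-(benzyloxy)-4-[4-(benzyloxy)benzyl]phenyl}methanol | OCc1ccc(Cc2ccc(OCc3ccccc3)cc2)c(OCc2ccccc2)c1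
F6 | step 9 | 3-(benzyloxy)-4-[4-(benzyloxy)benzyl]benzaldehyde | O=Cc1ccc(Cc2ccc(OCc3ccccc3)cc2)c(OCc2ccccc2)c1
F7 | step 9 | methyl 2-{3-(benzyloxy)-2,6-bis[4-(benzyloxy)benzyl]-5-methoxyphenyl}-3-{3-(benzyloxy)-4-[4-(benzyloxy)benzyl]phenyl}-3-hydroxypropanoate (racemic diastereomer mixture) | COC(=O)C(C(O)c1ccc(Cc2ccc(OCc3ccccc3)cc2)c(OCc2ccccc2)c1)c1c(Cc2ccc(OCc3ccccc3)cc2)c(OCc2ccccc2)cc(OC)c1Cc1ccc(OCc2ccccc2)cc1
F8 | step 12 | 2-{3-(benzyloxy)-2,6-bis[4-(benzyloxy)benzyl]-5-methoxyphenyl}-1-{3-(benzyloxy)-4-[4-(benzyloxy)benzyl]phenyl}ethyl acetate (racemic) | CC(=O)OC(Cc1c(Cc2ccc(OCc3ccccc3)cc2)c(OCc2ccccc2)cc(OC)c1Cc1ccc(OCc2ccccc2)cc1)c1ccc(Cc2ccc(OCc3ccccc3)cc2)c(OCc2ccccc2)c1
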